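**Retrosynthetic overview**

1. Target 28 ⇐ oxidation of the C3 alcohol, 15,16-epoxide by bromohydrin closure, and MeCeCl2 addition to the C10 ketone of 23.
2. Oxepane and cyclohexane rings are made last, in one operation: silyl-triflate-triggered bis-epoxide oxa-/carbacyclization of enol silane 22 ⇐ 1,4-hydrosilylation of enone 21 ⇐ HWE of aldehyde 16 with bis-epoxy β-keto phosphonate 20 (geranyl bromide, Shi epoxidation).
3. Aldehyde 16 ⇐ Claisen rearrangement of allylic alcohol 14 (sets C14, moves the alkene to C15=C16) ⇐ Luche reduction of hydroazulenone 13.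
4. Key C18–C19 bond: SmI2 ketyl–olefin cyclization of keto dienone 12 (ketone carbon made nucleophilic, joined to the enone β-carbon) builds the cyclopentanol on the seven-membered ring.
5. 12 ⇐ Ito–Saegusa ring expansion ⇐ Cu-catalysed asymmetric conjugate addition to dienone 5 ⇐ isobutyraldehyde + ethyl vinyl ketone. Ring order: six (expanded to seven) → five → oxepane + cyclohexane → epoxide.

**Numbering key (used only for orientation):** C2 = O–CMe2; C3 = ketone; C4, C5 = oxepane CH2CH2; C6 = quaternary C–Me; C7 = O–CH; C8, C9 = CH2CH2; C10 = left C(OH)Me; C11 = CH carrying the linker; C12, C13 = linker; C14 = CH on the seven-membered ring; C15/C16 = epoxide C(Me)/CH; C17 = CH2; C18, C22 = ring-fusion CH; C19 = right C(OH)Me; C20, C21 = CH2CH2; C23 = CMe2.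

**Assumption:** the (S,R,R)-phosphoramidite is taken to give the R configuration at the new stereocentre in step 3 (future C22); if the sense is opposite, the (R,S,S)-ligand is used with no other change.

**Route**

Step 1
Reactants: 1 isobutyraldehyde; 2 ethyl vinyl ketone
Product: 4 2,4,4-trimethylcyclohex-2-en-1-one, via 2,2-dimethyl-5-oxoheptanal 3 (not isolated)
Conditions: H2SO4 (cat.), 45 °C; then PhH, reflux, Dean–Stark
Reagents that add atoms: none
Why: Acid-catalysed Michael addition of the aldehyde enol followed by intramolecular aldol condensation (Robinson annulation) can only close the six-membered ring through the ethyl CH2, which places the methyl on the enone α-carbon; no stereocentre is formed.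

Step 2
Reactants: 4 2,4,4-trimethylcyclohex-2-en-1-one
Product: 5 2,4,4-trimethylcyclohexa-2,5-dien-1-one
Conditions: DDQ (1.3 equiv), TsOH (cat.), 1,4-dioxane, reflux
Reagents that add atoms: none
Why: DDQ α',β'-dehydrogenation of a 4,4-disubstituted cyclohexenone stops at the cross-conjugated dienone because the quaternary carbon blocks aromatisation.

Step 3
Reactants: 5 2,4,4-trimethylcyclohexa-2,5-dien-1-one; 6 2-(2-bromoethyl)-2-methyl-1,3-dioxolane
Product: 9 {[(5R)-2,4,4-trimethyl-5-[2-(2-methyl-1,3-dioxolan-2-yl)ethyl]bicyclo[4.1.0]hept-2-en-1-yl]oxy}trimethylsilane, via zinc enolate 7 (not isolated), via silyl dienol ether 8 (not isolated)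
Conditions: 6, Mg, Et2O; ZnCl2 (0.5 equiv), then 1,4-dioxane, filter; 5, Cu(OTf)2 (2 mol %), (S,R,R)-BINOL bis(1-phenylethyl)amine phosphoramidite (4 mol %), PhMe, −30 °C; TMSOTf (1.05 equiv), −78 °C; then Et2Zn, CH2I2, 0 °C → rt
Reagents that add atoms: trimethylsilyl trifluoromethanesulfonate, C[Si](C)(C)OS(=O)(=O)C(F)(F)F; diiodomethane, ICI
Why: Cu/phosphoramidite-catalysed asymmetric conjugate addition of the dialkylzinc goes to the unsubstituted enone (the α-methyl enone is much less reactive) and the ligand sets the new stereocentre, after which the zinc dienolate is O-silylated and the electron-rich enol ether bond is cyclopropanated in the same flask (tandem conjugate addition–silylation–Simmons–Smith), the cyclopropane configuration being irrelevant.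

Step 4
Reactants: 9 siloxycyclopropane
Product: 12 (5R)-2,4,4-trimethyl-5-(3-oxobutyl)cyclohepta-2,6-dien-1-one, via chloro ketone 10 (not isolated), via ketal dienone 11 (not isolated)
Conditions: FeCl3 (2.5 equiv), DMF, 0 °C → rt; crude, NaOAc, MeOH, reflux; then 2 M aq. HCl, rt
Reagents that add atoms: water, O
Why: Ito–Saegusa ring expansion, in which Fe(III) oxidation cleaves the internal cyclopropane bond to the ring-expanded β-keto radical that is trapped as the β-chloro ketone, NaOAc eliminates HCl to the cross-conjugated cycloheptadienone and acid unmasks the methyl ketone, leaves the stereocentre untouched.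

Step 5 (key step)
Reactants: 12 keto dienone
Product: 13 (3R,3aR,8aR)-3-hydroxy-3,6,8,8-tetramethyl-2,3,3a,4,8,8a-hexahydroazulen-5(1H)-one
Conditions: SmI2 (2.2 equiv), THF–HMPA (10:1), 0.01 M, −78 °C; then sat. aq. NH4Cl
Reagents that add atoms: none
Why: SmI2 ketyl–olefin reductive cyclization joins the ketone carbon C19 (turned nucleophilic as its ketyl) 5-exo to the electrophilic enone β-carbon C18, the tether from C22 enforcing the cis ring fusion and the O–Sm group lying anti to the developing samarium dienolate so that the hydroxyl ends up cis to both ring-fusion hydrogens, while the product stays protected as its enolate until the quench.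

Step 6
Reactants: 13 hydroxy enone
Product: 14 (3R,3aR,5S,8aR)-3,6,8,8-tetramethyl-1,2,3,3a,4,5,8,8a-octahydroazulene-3,5-diol
Conditions: NaBH4, CeCl3·7H2O, MeOH, −78 → −40 °C
Reagents that add atoms: none
Why: Luche 1,2-reduction delivers hydride from the convex face of the cis-fused bicycle (the concave face is screened by the endo C19 methyl), placing the new C16 hydroxyl on the concave face.

Step 7
Reactants: 14 allylic alcohol
Product: 16 2-[(3R,3aR,7S,8aR)-3-hydroxy-3,6,8,8-tetramethyl-1,2,3,3a,4,7,8,8a-octahydroazulen-7-yl]acetaldehyde, via allyl vinyl ether 15 (not isolated)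
Conditions: n-butyl vinyl ether (solvent), Pd(TFA)2 (5 mol %), 4,7-diphenyl-1,10-phenanthroline (5 mol %), Et3N, 75 °C; evaporate; PhMe, 170 °C, sealed tube
Reagents that add atoms: butyl vinyl ether, C=COCCCC
Why: Pd(II)-catalysed transfer vinylation of the secondary allylic alcohol (the tertiary alcohol is inert) followed by thermal Claisen rearrangement delivers the CH2CHO group suprafacially to C14 on the face that carried the C16–O bond and moves the alkene to C15=C16.

Step 8
Reactants: 17 dimethyl (2-oxopropyl)phosphonate; 18 geranyl bromide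
Product: 19 dimethyl [(5E)-6,10-dimethyl-2-oxoundeca-5,9-dien-1-yl]phosphonate
Conditions: NaH, THF, 0 °C; n-BuLi, −10 °C; 18, 0 °C → rt; aq. NH4Cl
Reagents that add atoms: none
Why: γ-Alkylation of the β-keto phosphonate dianion occurs at the more basic terminal carbanion and the allylic bromide reacts by SN2 with retention of the E alkene.

Step 9
Reactants: 19 dienyl β-keto phosphonate
Product: 20 dimethyl [(5R,6R,9R)-5,6:9,10-diepoxy-6,10-dimethyl-2-oxoundecyl]phosphonate
Conditions: D-fructose-derived Shi ketone (0.3 equiv per alkene), Oxone, K2CO3, Bu4NHSO4, MeCN–CH2(OMe)2–aq. buffer (pH 10.5), 0 °C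
Reagents that add atoms: potassium peroxymonosulfate (Oxone), [K+].[O-]S(=O)(=O)OO
Why: Shi asymmetric epoxidation transfers oxygen from the chiral dioxirane to the same face of both electron-rich trisubstituted alkenes, giving the 6R,7R and 3R epoxides (target numbering).

Step 10
Reactants: 16 hydroazulenyl acetaldehyde; 20 bis-epoxy β-keto phosphonate
Product: 21 (2E)-1-[(3R,3aR,7S,8aR)-3-hydroxy-3,6,8,8-tetramethyl-1,2,3,3a,4,7,8,8a-octahydroazulen-7-yl]-6-{(2R,3R)-3-[2-((2R)-3,3-dimethyloxiran-2-yl)ethyl]-3-methyloxiran-2-yl}hex-2-en-4-one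
Conditions: LiCl, i-Pr2NEt, MeCN, rt
Reagents that add atoms: none
Why: Horner–Wadsworth–Emmons olefination under mild Masamune–Roush conditions gives the E-enone (C11=C12) without touching the epoxides or the free tertiary alcohol.

Step 11
Reactants: 21 bis-epoxy enone
Product: 22 (Z)-triethylsilyl enol ether of 21 (C10–OSiEt3, C10=C11)
Conditions: Et3SiH (1.5 equiv), RhCl(PPh3)3 (2 mol %), PhH, 50 °C
Reagents that add atoms: triethylsilane, CC[SiH](CC)CC
Why: Rh-catalysed 1,4-hydrosilylation of the enone through its s-cis conformer gives the (Z)-silyl enol ether regiospecifically at C10=C11, which fixes C11 as the carbon that closes the ring in the next step.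

Step 12
Reactants: 22 bis-epoxy enol silane
Product: 23 (3R,5aR,6R,9aR)-6-{2-[(3R,3aR,7S,8aR)-3-hydroxy-3,6,8,8-tetramethyl-1,2,3,3a,4,7,8,8a-octahydroazulen-7-yl]ethyl}-2,2,5a-trimethyl-3-[(triethylsilyl)oxy]octahydro-1-benzoxepin-7(2H)-one
Conditions: TESOTf (0.2 equiv), 2,6-di-tert-butyl-4-methylpyridine (0.5 equiv), CH2Cl2, −78 °C; aq. NaHCO3
Reagents that add atoms: none
Why: Lewis-acid-triggered tandem oxa-/carbacyclization of the 1,5-diepoxide, in which the 6,7-epoxide oxygen opens the silyl-activated 2,3-epoxide at C2 and the enol silane opens the resulting epoxonium ion at C6 with inversion through a chair transition state, gives the trans-fused oxepane–cyclohexanone with the C11 chain equatorial (C11 can also equilibrate to this isomer) and relays the silyl group to O3.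

Step 13
Reactants: 23 bicyclic ketone
Product: 25 (3R,5aR,6R,7S,9aR)-6-{2-[(3R,3aR,7S,8aR)-3-hydroxy-3,6,8,8-tetramethyl-1,2,3,3a,4,7,8,8a-octahydroazulen-7-yl]ethyl}-2,2,5a,7-tetramethyldecahydro-1-benzoxepine-3,7-diol, via triethylsilyl ether 24 (not isolated)
Conditions: MeLi, CeCl3, THF, −78 °C; then AcOH–THF–H2O (3:1:1), rt
Reagents that add atoms: methyllithium, [Li]C
Why: Organocerium 1,2-addition to the enolisable ketone comes from the equatorial direction because the axial C6 methyl blocks axial attack, giving the axial C10 hydroxyl, and mild acid then removes the secondary silyl ether.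

Step 14
Reactants: 25 triol
Product: 27 15,16-epoxide of 25 with the oxygen cis to the C14 side chain (14R,15R,16S), via bromohydrin 26 (not isolated)
Conditions: NBS, THF–H2O (4:1), 0 °C; then K2CO3, MeOH, rt
Reagents that add atoms: water, O
Why: Bromohydrin formation and base closure: the bromonium ion forms on the open convex face, water opens it anti at the tertiary C15, and intramolecular SN2 with inversion at C16 puts the epoxide on the concave face, cis to the C14 chain.

Step 15
Reactants: 27 epoxy triol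
Product: 28 CNP0259752.1 (target)
Conditions: Dess–Martin periodinane, NaHCO3, CH2Cl2, 0 °C → rt
Reagents that add atoms: none
Why: Dess–Martin oxidation converts the only secondary alcohol into the oxepanone while the tertiary alcohols and the buffered epoxide are unaffected.

**Compound list**

1 | isobutyraldehyde | CC(C)C=O | starting material
2 | ethyl vinyl ketone (pent-1-en-3-one) | CCC(=O)C=C | starting material
3 | 2,2-dimethyl-5-oxoheptanal | CCC(=O)CCC(C)(C)C=O | intermediate (not isolated)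
4 | 2,4,4-trimethylcyclohex-2-en-1-one | CC1=CC(C)(C)CCC1=O | intermediate
5 | 2,4,4-trimethylcyclohexa-2,5-dien-1-one | CC1=CC(C)(C)C=CC1=O | intermediate
6 | 2-(2-bromoethyl)-2-methyl-1,3-dioxolane | CC1(CCBr)OCCO1 | starting material
7 | zinc dienolate: [(3R)-4,4,6-trimethyl-3-[2-(2-methyl-1,3-dioxolan-2-yl)ethyl]cyclohexa-1,5-dien-1-olato][2-(2-methyl-1,3-dioxolan-2-yl)ethyl]zinc | CC1=CC(C)(C)[C@H](CCC2(C)OCCO2)C=C1O[Zn]CCC1(C)OCCO1 | intermediate (not isolated)
8 | trimethyl({(3R)-4,4,6-trimethyl-3-[2-(2-methyl-1,3-dioxolan-2-yl)ethyl]cyclohexa-1,5-dien-1-yl}oxy)silane | CC1=CC(C)(C)[C@H](CCC2(C)OCCO2)C=C1O[Si](C)(C)C | intermediate (not isolated)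
9 | {[(5R)-2,4,4-trimethyl-5-[2-(2-methyl-1,3-dioxolan-2-yl)ethyl]bicyclo[4.1.0]hept-2-en-1-yl]oxy}trimethylsilane (cyclopropane configuration not controlled, irrelevant) | C[Si](C)(C)OC12CC1[C@@H](CCC1(C)OCCO1)C(C)(C)C=C2C | intermediate
10 | 6-chloro-2,4,4-trimethyl-5-[2-(2-methyl-1,3-dioxolan-2-yl)ethyl]cyclohept-2-en-1-one (side-chain centre as in 9; C–Cl epimers) | O=C1C(C)=CC(C)(C)[C@H](CCC2(C)OCCO2)C(Cl)C1 | intermediate (not isolated)
11 | (5R)-2,4,4-trimethyl-5-[2-(2-methyl-1,3-dioxolan-2-yl)ethyl]cyclohepta-2,6-dien-1-one | O=C1C(C)=CC(C)(C)[C@H](CCC2(C)OCCO2)C=C1 | intermediate (not isolated)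
12 | (5R)-2,4,4-trimethyl-5-(3-oxobutyl)cyclohepta-2,6-dien-1-one | O=C1C(C)=CC(C)(C)[C@H](CCC(C)=O)C=C1 | intermediate
13 | (3R,3aR,8aR)-3-hydroxy-3,6,8,8-tetramethyl-2,3,3a,4,8,8a-hexahydroazulen-5(1H)-one (cis-fused; OH cis to both ring-fusion H) | O=C1C(C)=CC(C)(C)[C@@H]2CC[C@@](C)(O)[C@@H]2C1 | intermediate
14 | (3R,3aR,5S,8aR)-3,6,8,8-tetramethyl-1,2,3,3a,4,5,8,8a-octahydroazulene-3,5-diol | O[C@@H]1C(C)=CC(C)(C)[C@@H]2CC[C@@](C)(O)[C@@H]2C1 | intermediate
15 | 5-O-vinyl ether of 14 | C=CO[C@@H]1C(C)=CC(C)(C)[C@@H]2CC[C@@](C)(O)[C@@H]2C1 | intermediate (not isolated)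
16 | 2-[(3R,3aR,7S,8aR)-3-hydroxy-3,6,8,8-tetramethyl-1,2,3,3a,4,7,8,8a-octahydroazulen-7-yl]acetaldehyde | O=CC[C@@H]1C(C)(C)[C@@H]2CC[C@@](C)(O)[C@@H]2CC=C1C | intermediate
17 | dimethyl (2-oxopropyl)phosphonate | COP(=O)(OC)CC(C)=O | starting material
18 | geranyl bromide [(2E)-1-bromo-3,7-dimethylocta-2,6-diene] | CC(C)=CCC/C(C)=C/CBr | starting material
19 | dimethyl [(5E)-6,10-dimethyl-2-oxoundeca-5,9-dien-1-yl]phosphonate | COP(=O)(OC)CC(=O)CC/C=C(\C)CCC=C(C)C | intermediate
20 | dimethyl [(5R,6R,9R)-5,6:9,10-diepoxy-6,10-dimethyl-2-oxoundecyl]phosphonate | COP(=O)(OC)CC(=O)CC[C@H]1O[C@]1(C)CC[C@H]1OC1(C)C | intermediate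
21 | (2E)-1-[(3R,3aR,7S,8aR)-3-hydroxy-3,6,8,8-tetramethyl-1,2,3,3a,4,7,8,8a-octahydroazulen-7-yl]-6-{(2R,3R)-3-[2-((2R)-3,3-dimethyloxiran-2-yl)ethyl]-3-methyloxiran-2-yl}hex-2-en-4-one | CC1(C)O[C@@H]1CC[C@@]1(C)O[C@@H]1CCC(=O)/C=C/C[C@@H]1C(C)(C)[C@@H]2CC[C@@](C)(O)[C@@H]2CC=C1C | intermediate
22 | (Z)-triethylsilyl enol ether of 21 (OSiEt3 on C10, C10=C11 double bond, C12 now CH2) | CC1(C)O[C@@H]1CC[C@@]1(C)O[C@@H]1CC/C(O[Si](CC)(CC)CC)=C/CC[C@@H]1C(C)(C)[C@@H]2CC[C@@](C)(O)[C@@H]2CC=C1C | intermediate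
23 | (3R,5aR,6R,9aR)-6-{2-[(3R,3aR,7S,8aR)-3-hydroxy-3,6,8,8-tetramethyl-1,2,3,3a,4,7,8,8a-octahydroazulen-7-yl]ethyl}-2,2,5a-trimethyl-3-[(triethylsilyl)oxy]octahydro-1-benzoxepin-7(2H)-one | CC1(C)O[C@@H]2CCC(=O)[C@H](CC[C@@H]3C(C)(C)[C@@H]4CC[C@@](C)(O)[C@@H]4CC=C3C)[C@@]2(C)CC[C@H]1O[Si](CC)(CC)CC | intermediate
24 | 3-O-triethylsilyl ether of 25 | CC1(C)O[C@@H]2CC[C@](C)(O)[C@H](CC[C@@H]3C(C)(C)[C@@H]4CC[C@@](C)(O)[C@@H]4CC=C3C)[C@@]2(C)CC[C@H]1O[Si](CC)(CC)CC | intermediate (not isolated)
25 | (3R,5aR,6R,7S,9aR)-6-{2-[(3R,3aR,7S,8aR)-3-hydroxy-3,6,8,8-tetramethyl-1,2,3,3a,4,7,8,8a-octahydroazulen-7-yl]ethyl}-2,2,5a,7-tetramethyldecahydro-1-benzoxepine-3,7-diol | CC1(C)O[C@@H]2CC[C@](C)(O)[C@H](CC[C@@H]3C(C)(C)[C@@H]4CC[C@@](C)(O)[C@@H]4CC=C3C)[C@@]2(C)CC[C@H]1O | intermediate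
26 | bromohydrin of 25: 15-OH on the concave face, 16-Br on the convex face (15R,16R) | CC1(C)O[C@@H]2CC[C@](C)(O)[C@H](CC[C@@H]3C(C)(C)[C@@H]4CC[C@@](C)(O)[C@@H]4C[C@@H](Br)[C@]3(C)O)[C@@]2(C)CC[C@H]1O | intermediate (not isolated)
27 | 15,16-epoxide of 25, oxygen cis to the C14 chain (14R,15R,16S); 3-hydroxy analogue of the target | CC1(C)O[C@@H]2CC[C@](C)(O)[C@H](CC[C@@H]3C(C)(C)[C@@H]4CC[C@@](C)(O)[C@@H]4C[C@@H]4O[C@@]43C)[C@@]2(C)CC[C@H]1O | intermediate
28 | CNP0259752.1 | CC1(C)O[C@@H]2CC[C@](C)(O)[C@H](CC[C@@H]3C(C)(C)[C@@H]4CC[C@@](C)(O)[C@@H]4C[C@@H]4O[C@@]43C)[C@@]2(C)CCC1=O | target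

**Totals**

Total steps: 15. Longest linear sequence: 13 (steps 1–7, then 10–15).

**Three steps most likely to fail**

Step 5 (SmI2 cyclization). The dienone may be reduced before the ketone, which could give dimers, over-reduction or the other C19 epimer. The fallback sets out from 12 and comes back at 13. The kinetic enolate of the methyl ketone is trapped (LiHMDS with TESCl present, THF, −78 °C) as the terminal triethylsilyl enol ether F1. F1 is treated with Fe(acac)3 and PhSiH3 in EtOH at 60 °C: hydrogen-atom transfer to the enol ether CH2 gives a tertiary α-silyloxy radical that closes 5-exo on the enone β-carbon to the cis-fused silyl ether F2. TBAF then gives 13. The radical here comes from an alkene by hydrogen-atom transfer, not from electron transfer to a carbonyl.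

Step 12 (late epoxide cascade on a C35 substrate). The fallback sets out from 20 (with 16) and comes back at 25. The small fragment is cyclised first: BF3·OEt2 (CH2Cl2, −78 → −20 °C) on 20, whose β-keto phosphonate enol terminates the same oxa-/carbacyclization, gives the bicyclic α-phosphono ketone F3. Horner–Wadsworth–Emmons reaction of F3 with 16 (Ba(OH)2, wet THF) gives the exocyclic enone F4. Conjugate reduction with Stryker's reagent gives the hydroxy ketone F5, with the C11 chain equatorial after equilibration. MeLi/CeCl3 (excess) on F5 gives 25 directly.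

Step 14 (face selectivity of the epoxide). If the bromonium ion forms on the concave face, the sequence gives the 15,16-epimeric epoxide. The fallback sets out from 25 and comes back at 27: anti addition/closure is replaced by direct syn oxygen transfer (mCPBA, NaHCO3, CH2Cl2, 0 °C, or dimethyldioxirane), which puts oxygen on the face the bromine would have taken. It makes no new compound (F0).

**Further compounds**

F1 | step 5 | (5R)-2,4,4-trimethyl-5-{3-[(triethylsilyl)oxy]but-3-en-1-yl}cyclohepta-2,6-dien-1-one | O=C1C(C)=CC(C)(C)[C@H](CCC(=C)O[Si](CC)(CC)CC)C=C1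
F2 | step 5 | 3-O-triethylsilyl ether of 13 | O=C1C(C)=CC(C)(C)[C@@H]2CC[C@@](C)(O[Si](CC)(CC)CC)[C@@H]2C1
F3 | step 12 | bicyclic α-phosphono ketone: trans-fused 3-hydroxy-2,2,5a-trimethyl-7-oxo-decahydro-1-benzoxepine carrying P(O)(OMe)2 at C6 of the ring system (ring stereocentres as in 23; epimers at the phosphonate carbon) | CC1(C)O[C@@H]2CCC(=O)C(P(=O)(OC)OC)[C@@]2(C)CC[C@H]1O
F4 | step 12 | exocyclic enone: F5 with a C11=C12 double bond (E expected) | CC1(C)O[C@@H]2CCC(=O)C(=CC[C@@H]3C(C)(C)[C@@H]4CC[C@@](C)(O)[C@@H]4CC=C3C)[C@@]2(C)CC[C@H]1O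
F5 | step 12 | 3-hydroxy ketone: 23 without the triethylsilyl group | CC1(C)O[C@@H]2CCC(=O)[C@H](CC[C@@H]3C(C)(C)[C@@H]4CC[C@@](C)(O)[C@@H]4CC=C3C)[C@@]2(C)CC[C@H]1O
F0 | step 14 | none | none
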